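**Plan**

- Retrosynthesis cuts the chroman O–CMe2 bond first. It then cuts the three aryl–C5 bonds together (C7–CMe2, C2'–CH2, C6'–CH2), back to three allyl aryl ethers. Last, it cuts the furan ring at O1–C2 and C2=C3 into a salicyl phosphonium salt and a benzoyl chloride.
- Enabling feature: each C5 unit sits ortho to a phenolic oxygen (the quaternary carbon on C7 beside O6, the CH2 on C2' beside O3', the CH2 on C6' beside O5'). Ring C keeps a twofold symmetry until the dihydropyran closes, so three oxygen-to-carbon [3,3] shifts can place all three units.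
- Forward: the ring A and ring C building blocks are made separately, and the furan ring (ring B) arises by acylation and intramolecular Wittig closure. One thermolysis then moves the three allyl groups from oxygen to carbon, and the dihydropyran (ring D) closes last on one of two equivalent prenyl/phenol pairs.
- Stereochemistry: the target has no stereocentre and no stereogenic double bond, so nothing has to be controlled.

Key step: step 10

Numbering: benzofuran locants O1, C2, C3, C3a, C4 to C7, C7a (ring A is the benzo ring); primed locants for the pendant ring C, with C1' bonded to C2.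
Assumption: methyl 4-bromo-3,5-dihydroxybenzoate, the methyl ester of 4-bromo-3,5-dihydroxybenzoic acid, is taken as a catalogue compound.

**Route**

Step 1
Reactants: 1 2,4,6-trihydroxybenzaldehyde; 2 prenyl bromide
Product: 3 2,6-dihydroxy-4-(3-methylbut-2-enyloxy)benzaldehyde
Conditions: 2 (1.0 equiv), K2CO3 (1.0 equiv), acetone, 0 °C to rt
Reagents that add atoms: prenyl bromide (compound 2), CC(C)=CCBr
Why: Williamson etherification with one equivalent of halide and a weak base should go to the 4-hydroxyl, which is the most acidic (para to the formyl group and not held in the hydrogen bond to the carbonyl oxygen), as is usual for 2,4,6-trihydroxyaryl carbonyl compounds.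

Step 2
Reactants: 3 2,6-dihydroxy-4-(3-methylbut-2-enyloxy)benzaldehyde
Product: 4 2-hydroxy-4-(3-methylbut-2-enyloxy)-6-(triisopropylsilyloxy)benzaldehyde
Conditions: triisopropylsilyl chloride (1.05 equiv), imidazole, DMF, 0 °C to rt
Reagents that add atoms: triisopropylsilyl chloride, CC(C)[Si](Cl)(C(C)C)C(C)C
Why: Silylation of one of the two equivalent ortho phenols leaves the other locked in the hydrogen bond to the formyl oxygen and far less reactive, so the bulky chlorosilane should stop at the mono ether (phenol silylation).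

Step 3
Reactants: 4 2-hydroxy-4-(3-methylbut-2-enyloxy)-6-(triisopropylsilyloxy)benzaldehyde
Product: 5 2-(hydroxymethyl)-5-(3-methylbut-2-enyloxy)-3-(triisopropylsilyloxy)phenol
Conditions: NaBH4, THF/EtOH, −10 to 0 °C; aq. NH4Cl; used at once
Reagents that add atoms: none
Why: Borohydride reduction of the aldehyde at low temperature leaves the prenyl ether alone, and the bulky triisopropylsilyl group is chosen because it resists base-induced oxygen-to-oxygen silyl migration to the new benzylic alkoxide.

Step 4
Reactants: 5 2-(hydroxymethyl)-5-(3-methylbut-2-enyloxy)-3-(triisopropylsilyloxy)phenol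
Product: 6 [2-hydroxy-4-(3-methylbut-2-enyloxy)-6-(triisopropylsilyloxy)benzyl]triphenylphosphonium bromide
Conditions: PPh3·HBr (1.05 equiv), MeCN, 0 °C to rt; trituration with Et2O
Reagents that add atoms: triphenylphosphine hydrobromide, [PH+](c1ccccc1)(c1ccccc1)c1ccccc1.[Br-]
Why: The benzylic alcohol, activated by three ring oxygens, ionises under the mild acidity of the phosphonium salt to an ortho-quinone methide type cation that triphenylphosphine captures, the standard entry to (2-hydroxybenzyl)phosphonium salts, while this weak acid at room temperature should spare the prenyl and silyl ethers.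

Step 5
Reactants: 7 methyl 4-bromo-3,5-dihydroxybenzoate; 8 3-chloro-3-methylbut-1-yne
Product: 9 methyl 4-bromo-3,5-bis(2-methylbut-3-yn-2-yloxy)benzoate
Conditions: 8 (3 equiv), DBU (3 equiv), CuCl2·2H2O (1 mol %), MeCN, 0 °C to rt
Reagents that add atoms: 3-chloro-3-methylbut-1-yne (compound 8), C#CC(C)(C)Cl
Why: Copper-catalysed etherification of phenols with a tertiary propargylic chloride and an amidine base is the established route to hindered aryl 1,1-dimethylpropargyl ethers and tolerates the ortho bromine and the ester.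

Step 6
Reactants: 9 methyl 4-bromo-3,5-bis(2-methylbut-3-yn-2-yloxy)benzoate
Product: 10 4-bromo-3,5-bis(2-methylbut-3-yn-2-yloxy)benzoic acid
Conditions: LiOH·H2O, THF/MeOH/H2O, rt; then 1 M HCl at 0 °C to pH 3
Reagents that add atoms: lithium hydroxide monohydrate, [Li+].[OH-].O
Why: Ester saponification by hydroxide does not touch aryl ethers, terminal alkynes or the aryl bromide, and brief cold acidification spares the tertiary propargylic ethers.

Step 7
Reactants: 10 4-bromo-3,5-bis(2-methylbut-3-yn-2-yloxy)benzoic acid
Product: 11 4-bromo-3,5-bis(2-methylbut-3-yn-2-yloxy)benzoyl chloride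
Conditions: 1-chloro-N,N,2-trimethylprop-1-en-1-amine (1.2 equiv), CH2Cl2, 0 °C to rt; evaporated and used crude
Reagents that add atoms: 1-chloro-N,N,2-trimethylprop-1-en-1-amine, CC(C)=C(Cl)N(C)C
Why: The α-chloroenamine turns the acid into its chloride under neutral conditions, so no free HCl is present that could ionise the tertiary propargylic ethers (acid chloride formation with the Ghosez reagent).

Step 8
Reactants: 6 [2-hydroxy-4-(3-methylbut-2-enyloxy)-6-(triisopropylsilyloxy)benzyl]triphenylphosphonium bromide; 11 4-bromo-3,5-bis(2-methylbut-3-yn-2-yloxy)benzoyl chloride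
Product: 13 2-[4-bromo-3,5-bis(2-methylbut-3-yn-2-yloxy)phenyl]-6-(3-methylbut-2-enyloxy)-4-(triisopropylsilyloxy)benzofuran, via O-aroyl phosphonium bromide 12 (not isolated)
Conditions: 11 (1.05 equiv), Et3N (4 equiv), toluene, rt then 95 °C
Reagents that add atoms: none
Why: O-acylation of the phenol, deprotonation of the benzylic phosphonium salt to the ylide and intramolecular Wittig olefination of the ester carbonyl close the furan ring (acylation–Wittig benzofuran synthesis), at a temperature below that at which aryl propargyl ethers rearrange.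

Step 9
Reactants: 13 2-[4-bromo-3,5-bis(2-methylbut-3-yn-2-yloxy)phenyl]-6-(3-methylbut-2-enyloxy)-4-(triisopropylsilyloxy)benzofuran
Product: 14 2-[4-bromo-3,5-bis(2-methylbut-3-en-2-yloxy)phenyl]-6-(3-methylbut-2-enyloxy)-4-(triisopropylsilyloxy)benzofuran
Conditions: H2 (1 atm), Lindlar catalyst (Pd on CaCO3 poisoned with Pb(OAc)2), quinoline, EtOAc, rt, monitored; filtered, concentrated below 30 °C, used directly
Reagents that add atoms: none
Why: Lindlar semi-hydrogenation of the two terminal alkynes should stop at the vinyl groups and leave the trisubstituted prenyl double bond, the benzofuran and the aryl bromide untouched.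

Step 10
Reactants: 14 2-[4-bromo-3,5-bis(2-methylbut-3-en-2-yloxy)phenyl]-6-(3-methylbut-2-enyloxy)-4-(triisopropylsilyloxy)benzofuran
Product: 16 2-[4-bromo-3,5-dihydroxy-2,6-bis(3-methylbut-2-enyl)phenyl]-7-(2-methylbut-3-en-2-yl)-4-(triisopropylsilyloxy)benzofuran-6-ol, via ring C doubly rearranged diol 15 (not isolated)
Conditions: degassed N,N-diethylaniline (0.05 M), argon, 130 °C until both tertiary ethers are gone, then 190 °C; cooled, EtOAc, cold 1 M HCl wash
Reagents that add atoms: none
Why: Each of the three allyl aryl ethers undergoes a concerted, suprafacial, chair-like [3,3] sigmatropic shift (aromatic Claisen rearrangement) to an ortho cyclohexadienone that tautomerises to the phenol, with the allyl unit inverted each time, so the tertiary ethers on O3' and O5' deliver their CH2 ends to C2' and C6' (prenyl groups) near 130 °C and the primary prenyl ether on O6 delivers its CMe2 end to C7 (1,1-dimethylallyl group) near 190 °C. The closest known reactions are the thermal rearrangement of aryl 1,1-dimethylallyl ethers to ortho-prenylphenols and of aryl prenyl ethers to ortho-(1,1-dimethylallyl)phenols in N,N-diethylaniline; here both are run in one flask on one substrate. No ring is closed and no stereocentre is formed, so neither a closure mode nor a stereocontrol element is involved. Site selectivity is needed on both rings: on ring C the bromine occupies C4', where a shift would give a dienone that cannot enolise and can only revert, so each ether ends at its free ortho carbon; on ring A the para position is the ring-fusion carbon C3a, and of the two ortho carbons C7 is preferred because the C6–C7 bond of a benzofuran has the higher double-bond character (as 7-allyloxycoumarins go to C8) and because the triisopropylsilyloxy group crowds C5. The amine solvent keeps the medium basic, which together with the staged temperature and stopping once diol 15 is consumed should hold back closure of the new phenols onto their allyl neighbours.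

Step 11
Reactants: 16 2-[4-bromo-3,5-dihydroxy-2,6-bis(3-methylbut-2-enyl)phenyl]-7-(2-methylbut-3-en-2-yl)-4-(triisopropylsilyloxy)benzofuran-6-ol
Product: 17 2-[3,5-dihydroxy-2,6-bis(3-methylbut-2-enyl)phenyl]-7-(2-methylbut-3-en-2-yl)-4-(triisopropylsilyloxy)benzofuran-6-ol
Conditions: Bu3SnH (2 equiv), AIBN (0.2 equiv), degassed toluene, 90 °C; MeCN/hexane partition
Reagents that add atoms: none
Why: Radical-chain hydrodebromination, in which the stannyl radical abstracts bromine and the aryl σ-radical at C4' takes hydrogen from the tin hydride, should be clean because no double bond is within reach of C4' for cyclisation and hydrostannylation of unactivated alkenes is slow.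

Step 12
Reactants: 17 2-[3,5-dihydroxy-2,6-bis(3-methylbut-2-enyl)phenyl]-7-(2-methylbut-3-en-2-yl)-4-(triisopropylsilyloxy)benzofuran-6-ol
Product: 18 5-[6-hydroxy-7-(2-methylbut-3-en-2-yl)-4-(triisopropylsilyloxy)benzofuran-2-yl]-2,2-dimethyl-6-(3-methylbut-2-enyl)chroman-7-ol
Conditions: Amberlyst 15 (sulfonic acid resin), CH2Cl2, rt, stopped near half conversion; 17 recovered and resubmitted
Reagents that add atoms: none
Why: Acid-catalysed intramolecular hydroalkoxylation, in which Markovnikov protonation of a prenyl double bond gives a tertiary cation that the neighbouring phenol oxygen captures to form the 2,2-dimethylchroman, gives the same product from either of the two symmetry-equivalent prenyl/hydroxyl pairs, while the vinyl group on ring A would need a secondary cation and should react much more slowly.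

Step 13
Reactants: 18 5-[6-hydroxy-7-(2-methylbut-3-en-2-yl)-4-(triisopropylsilyloxy)benzofuran-2-yl]-2,2-dimethyl-6-(3-methylbut-2-enyl)chroman-7-ol
Product: 19 artopetelin C
Conditions: Bu4NF (1.1 equiv), AcOH (1.1 equiv), THF, 0 °C
Reagents that add atoms: none
Why: Fluoride cleaves the aryl silyl ether through formation of the strong Si–F bond, and the acetic acid buffer keeps the electron-rich phenol from sitting as an oxidisable phenoxide (fluoride desilylation).

**Compound list**

1 | 2,4,6-trihydroxybenzaldehyde | O=Cc1c(O)cc(O)cc1O | starting material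
2 | prenyl bromide (1-bromo-3-methylbut-2-ene) | CC(C)=CCBr | starting material
3 | 2,6-dihydroxy-4-(3-methylbut-2-enyloxy)benzaldehyde | CC(C)=CCOc1cc(O)c(C=O)c(O)c1 | intermediate
4 | 2-hydroxy-4-(3-methylbut-2-enyloxy)-6-(triisopropylsilyloxy)benzaldehyde | CC(C)=CCOc1cc(O)c(C=O)c(O[Si](C(C)C)(C(C)C)C(C)C)c1 | intermediate
5 | 2-(hydroxymethyl)-5-(3-methylbut-2-enyloxy)-3-(triisopropylsilyloxy)phenol | CC(C)=CCOc1cc(O)c(CO)c(O[Si](C(C)C)(C(C)C)C(C)C)c1 | intermediate
6 | [2-hydroxy-4-(3-methylbut-2-enyloxy)-6-(triisopropylsilyloxy)benzyl]triphenylphosphonium bromide | CC(C)=CCOc1cc(O)c(C[P+](c2ccccc2)(c2ccccc2)c2ccccc2)c(O[Si](C(C)C)(C(C)C)C(C)C)c1.[Br-] | intermediate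
7 | methyl 4-bromo-3,5-dihydroxybenzoate | COC(=O)c1cc(O)c(Br)c(O)c1 | starting material
8 | 3-chloro-3-methylbut-1-yne | C#CC(C)(C)Cl | starting material
9 | methyl 4-bromo-3,5-bis(2-methylbut-3-yn-2-yloxy)benzoate | COC(=O)c1cc(OC(C)(C)C#C)c(Br)c(OC(C)(C)C#C)c1 | intermediate
10 | 4-bromo-3,5-bis(2-methylbut-3-yn-2-yloxy)benzoic acid | OC(=O)c1cc(OC(C)(C)C#C)c(Br)c(OC(C)(C)C#C)c1 | intermediate
11 | 4-bromo-3,5-bis(2-methylbut-3-yn-2-yloxy)benzoyl chloride | ClC(=O)c1cc(OC(C)(C)C#C)c(Br)c(OC(C)(C)C#C)c1 | intermediate
12 | [2-[4-bromo-3,5-bis(2-methylbut-3-yn-2-yloxy)benzoyloxy]-4-(3-methylbut-2-enyloxy)-6-(triisopropylsilyloxy)benzyl]triphenylphosphonium bromide (not isolated) | CC(C)=CCOc1cc(OC(=O)c2cc(OC(C)(C)C#C)c(Br)c(OC(C)(C)C#C)c2)c(C[P+](c2ccccc2)(c2ccccc2)c2ccccc2)c(O[Si](C(C)C)(C(C)C)C(C)C)c1.[Br-] | intermediate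
13 | 2-[4-bromo-3,5-bis(2-methylbut-3-yn-2-yloxy)phenyl]-6-(3-methylbut-2-enyloxy)-4-(triisopropylsilyloxy)benzofuran | CC(C)=CCOc1cc(O[Si](C(C)C)(C(C)C)C(C)C)c2cc(oc2c1)-c1cc(OC(C)(C)C#C)c(Br)c(OC(C)(C)C#C)c1 | intermediate
14 | 2-[4-bromo-3,5-bis(2-methylbut-3-en-2-yloxy)phenyl]-6-(3-methylbut-2-enyloxy)-4-(triisopropylsilyloxy)benzofuran | CC(C)=CCOc1cc(O[Si](C(C)C)(C(C)C)C(C)C)c2cc(oc2c1)-c1cc(OC(C)(C)C=C)c(Br)c(OC(C)(C)C=C)c1 | intermediate
15 | 2-[4-bromo-3,5-dihydroxy-2,6-bis(3-methylbut-2-enyl)phenyl]-6-(3-methylbut-2-enyloxy)-4-(triisopropylsilyloxy)benzofuran (not isolated) | CC(C)=CCOc1cc(O[Si](C(C)C)(C(C)C)C(C)C)c2cc(oc2c1)-c1c(CC=C(C)C)c(O)c(Br)c(O)c1CC=C(C)C | intermediate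
16 | 2-[4-bromo-3,5-dihydroxy-2,6-bis(3-methylbut-2-enyl)phenyl]-7-(2-methylbut-3-en-2-yl)-4-(triisopropylsilyloxy)benzofuran-6-ol | C=CC(C)(C)c1c(O)cc(O[Si](C(C)C)(C(C)C)C(C)C)c2cc(oc12)-c1c(CC=C(C)C)c(O)c(Br)c(O)c1CC=C(C)C | intermediate
17 | 2-[3,5-dihydroxy-2,6-bis(3-methylbut-2-enyl)phenyl]-7-(2-methylbut-3-en-2-yl)-4-(triisopropylsilyloxy)benzofuran-6-ol | C=CC(C)(C)c1c(O)cc(O[Si](C(C)C)(C(C)C)C(C)C)c2cc(oc12)-c1c(CC=C(C)C)c(O)cc(O)c1CC=C(C)C | intermediate
18 | 5-[6-hydroxy-7-(2-methylbut-3-en-2-yl)-4-(triisopropylsilyloxy)benzofuran-2-yl]-2,2-dimethyl-6-(3-methylbut-2-enyl)chroman-7-ol | C=CC(C)(C)c1c(O)cc(O[Si](C(C)C)(C(C)C)C(C)C)c2cc(-c3c(CC=C(C)C)c(O)cc4c3CCC(C)(C)O4)oc12 | intermediate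
19 | artopetelin C | C=CC(C)(C)c1c(O)cc(O)c2cc(-c3c(CC=C(C)C)c(O)cc4c3CCC(C)(C)O4)oc12 | target

**Count**

Total steps: 13. Longest linear sequence: 10 steps (steps 1 to 4, then 8 to 13, from 2,4,6-trihydroxybenzaldehyde); the ring C arm (steps 5 to 7) joins at step 8.

**Steps most likely to fail**

1. Step 10. The tertiary allyl ethers may be lost as isoprene before they rearrange. The third shift may go partly to C5. At 190 °C the new C6 phenol may add to its vinyl neighbour or the side chain may isomerise (abnormal Claisen), and the ring C prenylphenols may degrade on long heating. The fallback runs the shifts in two stages with the phenols capped. It sets out from 14, which is heated in N,N-diethylaniline only to 130 °C, and diol 15 is isolated. Acetylation (Ac2O, pyridine, DMAP, CH2Cl2, 0 °C) gives 2-[3,5-diacetoxy-4-bromo-2,6-bis(3-methylbut-2-enyl)phenyl]-6-(3-methylbut-2-enyloxy)-4-(triisopropylsilyloxy)benzofuran F1. Thermolysis of F1 in N,N-diethylaniline with Ac2O and NaOAc at 190 °C rearranges the prenyl ether and traps the new phenol at once as its ester, 2-[3,5-diacetoxy-4-bromo-2,6-bis(3-methylbut-2-enyl)phenyl]-6-acetoxy-7-(2-methylbut-3-en-2-yl)-4-(triisopropylsilyloxy)benzofuran F2. Ammonolysis of the three aryl acetates (NH3 in MeOH, 0 °C), which spares the silyl ether, comes back to the route at 16.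

2. Step 12. Because the two prenyl/phenol pairs are equivalent, ring closure may continue to the bis-chroman, and the conversion of a catalytic acid reaction is hard to hold at the mono stage. Prolonged acid may also close the C6 phenol onto the vinyl group or loosen the silyl ether. The fallback replaces proton catalysis by a stoichiometric soft electrophile, so that the extent of reaction is fixed by the reagent charge; the mono/bis statistics remain, and unreacted 17 is recycled as before. It sets out from 17: N-(phenylseleno)phthalimide (1.0 equiv) with catalytic camphorsulfonic acid in CH2Cl2 at −78 to 0 °C should add to one electron-rich trisubstituted double bond with capture by the neighbouring phenol, giving racemic 5-[6-hydroxy-7-(2-methylbut-3-en-2-yl)-4-(triisopropylsilyloxy)benzofuran-2-yl]-2,2-dimethyl-6-(3-methylbut-2-enyl)-3-(phenylselanyl)chroman-7-ol F3. Reductive removal of selenium (Bu3SnH, AIBN, toluene, 90 °C) comes back to the route at 18.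

3. Step 4. The very electron-rich benzylic alcohol may ionise and self-condense faster than triphenylphosphine captures it, and the acidic salt may cleave the prenyl ether. The fallback avoids the benzylic alcohol and phosphorus altogether and so also replaces steps 3 and 8. It sets out from aldehyde 4, whose phenol is acylated with acid chloride 11 (Et3N, DMAP, CH2Cl2, 0 °C) to give 2-formyl-5-(3-methylbut-2-enyloxy)-3-(triisopropylsilyloxy)phenyl 4-bromo-3,5-bis(2-methylbut-3-yn-2-yloxy)benzoate F4. Reductive oxo-ester coupling of the aldehyde and ester carbonyls with low-valent titanium (TiCl3 and Zn dust, THF, reflux, slow addition; McMurry-type benzofuran synthesis) closes the furan ring and comes back to the route at 13.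

**Further compounds**

F1 | step 10 | 2-[3,5-diacetoxy-4-bromo-2,6-bis(3-methylbut-2-enyl)phenyl]-6-(3-methylbut-2-enyloxy)-4-(triisopropylsilyloxy)benzofuran | CC(C)=CCOc1cc(O[Si](C(C)C)(C(C)C)C(C)C)c2cc(oc2c1)-c1c(CC=C(C)C)c(OC(C)=O)c(Br)c(OC(C)=O)c1CC=C(C)C
F2 | step 10 | 2-[3,5-diacetoxy-4-bromo-2,6-bis(3-methylbut-2-enyl)phenyl]-6-acetoxy-7-(2-methylbut-3-en-2-yl)-4-(triisopropylsilyloxy)benzofuran | C=CC(C)(C)c1c(OC(C)=O)cc(O[Si](C(C)C)(C(C)C)C(C)C)c2cc(oc12)-c1c(CC=C(C)C)c(OC(C)=O)c(Br)c(OC(C)=O)c1CC=C(C)C
F3 | step 12 | racemic 5-[6-hydroxy-7-(2-methylbut-3-en-2-yl)-4-(triisopropylsilyloxy)benzofuran-2-yl]-2,2-dimethyl-6-(3-methylbut-2-enyl)-3-(phenylselanyl)chroman-7-ol | C=CC(C)(C)c1c(O)cc(O[Si](C(C)C)(C(C)C)C(C)C)c2cc(-c3c(CC=C(C)C)c(O)cc4c3CC([Se]c3ccccc3)C(C)(C)O4)oc12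
F4 | step 4 | 2-formyl-5-(3-methylbut-2-enyloxy)-3-(triisopropylsilyloxy)phenyl 4-bromo-3,5-bis(2-methylbut-3-yn-2-yloxy)benzoate | CC(C)=CCOc1cc(OC(=O)c2cc(OC(C)(C)C#C)c(Br)c(OC(C)(C)C#C)c2)c(C=O)c(O[Si](C(C)C)(C(C)C)C(C)C)c1
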